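**Retrosynthetic overview**
- Target ⇐ tris-MOM chalcone (global acid deprotection) ⇐ saturated aryl ketone (Saegusa–Ito dehydrogenation sets the E-alkene).
- Key disconnection: the bond between the enone β-carbon and the prenylated ring. The β-carbon is used as a nucleophile (palladium homoenolate from a 1-arylcyclopropanol) and the aryl bromide is the electrophile.
- Cyclopropanol ⇐ methyl 3,4-bis(methoxymethoxy)benzoate (Kulinkovich) ⇐ methyl 3,4-dihydroxybenzoate.
- Aryl bromide ⇐ 4-bromo-3-methoxyphenol, by MOM protection and directed ortho-metalation/prenylation between the two oxygens.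
- Rings: both benzene rings are bought intact; the only ring made is the cyclopropanol (step 2), and it is opened again in the key step (step 5).

Assumption: the target has no stereocentre, so "single enantiomer" is read as the single E-alkene isomer shown; 4-bromo-3-methoxyphenol is taken as a catalogue starting material.

**Step 1**
Reactants: 1 methyl 3,4-dihydroxybenzoate; 2 chloromethyl methyl ether (MOMCl)
Product: 3 methyl 3,4-bis(methoxymethoxy)benzoate
Conditions: MOMCl (2.5 equiv), iPr2NEt (3 equiv), CH2Cl2, 0 °C → rt
Reagents that add atoms: chloromethyl methyl ether (2), COCCl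
Why: O-alkylation of both catechol hydroxyls (MOM protection, Williamson type) masks the acidic OH groups for the Grignard and palladium steps, and the acetals are removed together in the last step.

**Step 2**
Reactants: 3 methyl 3,4-bis(methoxymethoxy)benzoate; 4 ethylmagnesium bromide
Product: 5 1-[3,4-bis(methoxymethoxy)phenyl]cyclopropan-1-ol
Conditions: EtMgBr (2.6 equiv, slow addition), Ti(OiPr)4 (0.3 equiv), THF, 0 °C → rt; aq NH4Cl
Reagents that add atoms: ethylmagnesium bromide (4), CC[Mg]Br
Why: Kulinkovich cyclopropanation, in which the titanacyclopropane formed from EtMgBr and Ti(OiPr)4 acts as a 1,2-dicarbanion and adds twice to the ester carbonyl, giving the 1-arylcyclopropanol (the masked homoenolate of the aryl ketone) while the MOM ethers are inert.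

**Step 3**
Reactants: 6 4-bromo-3-methoxyphenol; 2 chloromethyl methyl ether (MOMCl)
Product: 7 1-bromo-2-methoxy-4-(methoxymethoxy)benzene
Conditions: MOMCl (1.2 equiv), iPr2NEt (1.5 equiv), CH2Cl2, 0 °C → rt
Reagents that add atoms: chloromethyl methyl ether (2), COCCl
Why: MOM protection of the phenol (O-alkylation) removes the acidic proton and installs the OMOM group that directs the metalation in step 4.

**Step 4**
Reactants: 7 1-bromo-2-methoxy-4-(methoxymethoxy)benzene; 8 1-bromo-3-methylbut-2-ene (prenyl bromide)
Product: 10 1-bromo-2-methoxy-4-(methoxymethoxy)-3-(3-methylbut-2-en-1-yl)benzene, via aryllithium 9 (not isolated)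
Conditions: LDA (commercial solution, 1.2 equiv), THF, −78 °C, 1 h; then 8 (1.5 equiv), −78 → 0 °C
Reagents that add atoms: 1-bromo-3-methylbut-2-ene (8), CC(C)=CCBr
Why: Directed ortho-metalation, in which the lithium amide (which does not undergo Br/Li exchange) removes the proton flanked by OMe and OMOM, the most acidic and doubly coordinated site, and the aryllithium is alkylated by prenyl bromide in an SN2 sense.

**Step 5**
Reactants: 5 1-[3,4-bis(methoxymethoxy)phenyl]cyclopropan-1-ol; 10 1-bromo-2-methoxy-4-(methoxymethoxy)-3-(3-methylbut-2-en-1-yl)benzene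
Product: 11 1-[3,4-bis(methoxymethoxy)phenyl]-3-[2-methoxy-4-(methoxymethoxy)-3-(3-methylbut-2-en-1-yl)phenyl]propan-1-one
Conditions: 5 (1.3 equiv), Pd(OAc)2 (5 mol%), XPhos (10 mol%), Cs2CO3 (2 equiv), toluene, 80 °C
Reagents that add atoms: none
Why: Palladium-catalysed cross-coupling of a cyclopropanol-derived ketone homoenolate with an aryl bromide: oxidative addition of 10, exchange of bromide for the cyclopropoxide of 5, strain-driven β-carbon elimination to the Pd(II) homoenolate and C(sp2)–C(sp3) reductive elimination (favoured over β-hydride elimination by the bulky biarylphosphine) join the ketone β-carbon, used here as a nucleophile, to the aryl carbon.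

**Step 6**
Reactants: 11 1-[3,4-bis(methoxymethoxy)phenyl]-3-[2-methoxy-4-(methoxymethoxy)-3-(3-methylbut-2-en-1-yl)phenyl]propan-1-one
Product: 13 (2E)-1-[3,4-bis(methoxymethoxy)phenyl]-3-[2-methoxy-4-(methoxymethoxy)-3-(3-methylbut-2-en-1-yl)phenyl]prop-2-en-1-one, via silyl enol ether 12 (not isolated)
Conditions: LiHMDS (commercial solution, 1.2 equiv), TMSCl (1.3 equiv), THF, −78 → 0 °C; evaporate; then Pd(OAc)2 (1.1 equiv), MeCN, rt
Reagents that add atoms: none
Why: Saegusa–Ito oxidation, in which the silyl enol ether is converted by Pd(OAc)2 into a palladium enolate that undergoes syn β-hydride elimination from the benzylic CH2 to give the conjugated enone as the thermodynamically favoured E isomer (the only stereo element of the target is set here), while the trisubstituted prenyl alkene is a poor ligand for Pd(II) and is left alone.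

**Step 7**
Reactants: 13 (2E)-1-[3,4-bis(methoxymethoxy)phenyl]-3-[2-methoxy-4-(methoxymethoxy)-3-(3-methylbut-2-en-1-yl)phenyl]prop-2-en-1-one
Product: 14 licoagrochalcone C, (2E)-1-(3,4-dihydroxyphenyl)-3-[4-hydroxy-2-methoxy-3-(3-methylbut-2-en-1-yl)phenyl]prop-2-en-1-one
Conditions: 3 M aq HCl, MeOH, 40 °C
Reagents that add atoms: none
Why: Acid-catalysed acetal exchange with methanol (MOM removal) frees all three phenols, and the mild temperature keeps the ortho-prenylphenol from cyclising to the chroman and leaves the E-enone and the aryl methyl ether untouched.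

**Compound list**
1 | methyl 3,4-dihydroxybenzoate | COC(=O)c1ccc(O)c(O)c1 | starting material
2 | chloromethyl methyl ether (MOMCl) | COCCl | starting material
3 | methyl 3,4-bis(methoxymethoxy)benzoate | COCOc1ccc(C(=O)OC)cc1OCOC | intermediate
4 | ethylmagnesium bromide | CC[Mg]Br | starting material
5 | 1-[3,4-bis(methoxymethoxy)phenyl]cyclopropan-1-ol | COCOc1ccc(C2(O)CC2)cc1OCOC | intermediate
6 | 4-bromo-3-methoxyphenol | COc1cc(O)ccc1Br | starting material
7 | 1-bromo-2-methoxy-4-(methoxymethoxy)benzene | COCOc1ccc(Br)c(OC)c1 | intermediate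
8 | 1-bromo-3-methylbut-2-ene (prenyl bromide) | CC(C)=CCBr | starting material
9 | [3-bromo-2-methoxy-6-(methoxymethoxy)phenyl]lithium | [Li]c1c(OC)c(Br)ccc1OCOC | intermediate (not isolated)
10 | 1-bromo-2-methoxy-4-(methoxymethoxy)-3-(3-methylbut-2-en-1-yl)benzene | COCOc1ccc(Br)c(OC)c1CC=C(C)C | intermediate
11 | 1-[3,4-bis(methoxymethoxy)phenyl]-3-[2-methoxy-4-(methoxymethoxy)-3-(3-methylbut-2-en-1-yl)phenyl]propan-1-one | COCOc1ccc(C(=O)CCc2ccc(OCOC)c(CC=C(C)C)c2OC)cc1OCOC | intermediate
12 | {[(1Z)-1-[3,4-bis(methoxymethoxy)phenyl]-3-[2-methoxy-4-(methoxymethoxy)-3-(3-methylbut-2-en-1-yl)phenyl]prop-1-en-1-yl]oxy}trimethylsilane | COCOc1ccc(/C(O[Si](C)(C)C)=C/Cc2ccc(OCOC)c(CC=C(C)C)c2OC)cc1OCOC | intermediate (not isolated)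
13 | (2E)-1-[3,4-bis(methoxymethoxy)phenyl]-3-[2-methoxy-4-(methoxymethoxy)-3-(3-methylbut-2-en-1-yl)phenyl]prop-2-en-1-one | COCOc1ccc(C(=O)/C=C/c2ccc(OCOC)c(CC=C(C)C)c2OC)cc1OCOC | intermediate
14 | licoagrochalcone C, (2E)-1-(3,4-dihydroxyphenyl)-3-[4-hydroxy-2-methoxy-3-(3-methylbut-2-en-1-yl)phenyl]prop-2-en-1-one | COc1c(/C=C/C(=O)c2ccc(O)c(O)c2)ccc(O)c1CC=C(C)C | target

**Totals**
Total step count: 7.
Longest linear sequence: 5 steps (1 → 3 → 5 → 11 → 13 → 14, or equally 6 → 7 → 10 → 11 → 13 → 14).

**Steps most likely to fail, with fallbacks**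

Step 5 (homoenolate cross-coupling). The risks are β-hydride elimination of the palladium homoenolate, base-induced opening of 5 to the propiophenone, and slow oxidative addition of the electron-rich, ortho-substituted bromide 10. The fallback sets out from 5 and 10 and comes back to the route at 13, so it also replaces step 6. Cyclopropanol 5 is opened oxidatively (Pd(OAc)2 cat., pyridine, O2, toluene, 80 °C) to the aryl vinyl ketone 1-[3,4-bis(methoxymethoxy)phenyl]prop-2-en-1-one F1. F1 is then joined to 10 by a Mizoroki–Heck reaction (Pd(OAc)2, P(o-tol)3, Et3N, DMF, 100 °C), which gives the E-enone 13 directly.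

Step 4 (metalation next to an aryl bromide). The risks are competing deprotonation ortho to bromine, halogen migration between aryllithium and aryl bromide, and incomplete alkylation. The fallback sets out from 6 and comes back at 10, replacing steps 3 and 4. The sodium phenoxide of 6 (NaH, toluene, 0 °C → rt) is C-alkylated with 8 at the ortho position flanked by the methoxy group, which helps hold the sodium ion there. This gives 4-bromo-3-methoxy-2-(3-methylbut-2-en-1-yl)phenol F2, which must be separated from the 6-prenyl isomer and the O-prenyl ether. MOM protection of F2 (MOMCl, iPr2NEt, CH2Cl2) then gives 10.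

Step 6 (dehydrogenation in the presence of the prenyl group and three MOM ethers). The risks are incomplete silylation and side reactions of Pd(II) with the electron-rich substrate. The fallback sets out from 11 and comes back at 13. The lithium enolate of 11 (LiHMDS, THF, −78 °C) is trapped with PhSeCl to give the racemic α-selanyl ketone 1-[3,4-bis(methoxymethoxy)phenyl]-3-[2-methoxy-4-(methoxymethoxy)-3-(3-methylbut-2-en-1-yl)phenyl]-2-(phenylselanyl)propan-1-one F3. Oxidation (H2O2, pyridine, CH2Cl2, 0 °C) and selenoxide syn-elimination then give the E-enone 13.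

**Further compounds**
F1 | step 5 | 1-[3,4-bis(methoxymethoxy)phenyl]prop-2-en-1-one | COCOc1ccc(C(=O)C=C)cc1OCOC
F2 | step 4 | 4-bromo-3-methoxy-2-(3-methylbut-2-en-1-yl)phenol | COc1c(Br)ccc(O)c1CC=C(C)C
F3 | step 6 | 1-[3,4-bis(methoxymethoxy)phenyl]-3-[2-methoxy-4-(methoxymethoxy)-3-(3-methylbut-2-en-1-yl)phenyl]-2-(phenylselanyl)propan-1-one (racemic) | COCOc1ccc(C(=O)C(Cc2ccc(OCOC)c(CC=C(C)C)c2OC)[Se]c2ccccc2)cc1OCOC
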